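**Retrosynthetic overview**

1. The target is (2R,3R)-6-(1,1-dimethylallyl)dihydrokaempferol. Its three MOM ethers are removed last; before that, ring C is closed (bond O1–C2) when the C8a phenol opens a (2R,3S)-aryl epoxy ketone at the benzylic carbon with inversion, C3 coming unchanged from the epoxide.
2. The strategy rests on C4a and C8a of ring A: two neighbouring ring carbons that carry the C4 acyl carbon and O1. This ortho acyl/oxygen pair is cut in one operation (bonds C4–C4a and O1–C8a) to an aryne and a glycidate, the aryne entering the carboxyl C–O bond.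
3. The aryne comes from an ortho-silylaryl triflate built from phloroglucinol: mono-O-prenylation, Claisen rearrangement (quaternary carbon on the future C6), size-based differentiation of the hydroxyl para to it, carbamate-directed ortho-silylation, triflation.
4. The glycidate comes from methyl 4-hydroxycinnamate: MOM protection, chiral dioxirane epoxidation (sets both stereocentres), silanolate ester cleavage.
5. Ring order: rings A and B are bought; ring C is the only ring made for the target and is closed in step 11.

Key step: step 10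

Remark: a free β-aryl glycidic acid loses CO2 with opening of the epoxide, so the acid partner of the key step is made and used as its anhydrous potassium salt 18. Flavanone numbering (O1, C2, C3, C4, C4a, C5–C8, C8a) is used for the target.

**Route**

Step 1
Reactants: 1 phloroglucinol; 2 3-methylbut-2-en-1-ol (prenol)
Product: 3 5-[(3-methylbut-2-en-1-yl)oxy]benzene-1,3-diol
Conditions: 1 (3 equiv, anhydrous), PPh3, DIAD, THF, 0 → 23 °C
Reagents that add atoms: none
Why: Mitsunobu etherification: the phenol, used in excess so that mono-etherification prevails, attacks the oxyphosphonium salt of the primary allylic alcohol through oxygen in an SN2 step, which avoids the ring C-alkylation that prenyl halides and base give with phloroglucinol.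

Step 2
Reactants: 3 5-[(3-methylbut-2-en-1-yl)oxy]benzene-1,3-diol
Product: 6 2-(2-methylbut-3-en-2-yl)benzene-1,3,5-triol, via bis-silyl ether 4 (not isolated), via tris-silyl ether 5 (not isolated)
Conditions: N,O-bis(trimethylsilyl)acetamide (4 equiv), N,N-diethylaniline, 180 °C; then 1 M aq. HCl–THF, 0 °C
Reagents that add atoms: none
Why: Aromatic Claisen rearrangement: the [3,3]-sigmatropic shift of the aryl prenyl ether brings the tertiary allyl terminus to one of the two equivalent ortho carbons and makes the quaternary 1,1-dimethylallyl group, while silylation of every hydroxyl keeps the new ortho phenol from the abnormal Claisen rearrangement and from adding to the vinyl group; the silyl ethers are hydrolysed on work-up.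

Step 3
Reactants: 6 2-(2-methylbut-3-en-2-yl)benzene-1,3,5-triol
Product: 7 3,5-dihydroxy-4-(2-methylbut-3-en-2-yl)phenyl N-(propan-2-yl)carbamate
Conditions: iPrNCO (1.0 equiv), Et3N (0.2 equiv), THF, −20 → 0 °C
Reagents that add atoms: isopropyl isocyanate, CC(C)N=C=O
Why: Amine-catalysed addition of a phenol to an isocyanate (carbamoylation): with one equivalent of reagent the hydroxyl para to the tertiary alkyl group should react first, because each of the other two sits next to the quaternary carbon.

Step 4
Reactants: 7 3,5-dihydroxy-4-(2-methylbut-3-en-2-yl)phenyl N-(propan-2-yl)carbamate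
Product: 8 3,5-bis(methoxymethoxy)-4-(2-methylbut-3-en-2-yl)phenyl N-(propan-2-yl)carbamate
Conditions: MOMCl, iPr2NEt, Bu4NI (cat.), CH2Cl2, 0 → 40 °C
Reagents that add atoms: chloromethyl methyl ether, COCCl
Why: MOM protection (O-alkylation of the two remaining phenols) under a tertiary amine, a base too weak to deprotonate the carbamate N–H and expel the isocyanate.

Step 5
Reactants: 8 3,5-bis(methoxymethoxy)-4-(2-methylbut-3-en-2-yl)phenyl N-(propan-2-yl)carbamate
Product: 12 3,5-bis(methoxymethoxy)-4-(2-methylbut-3-en-2-yl)-2-(trimethylsilyl)phenyl N-(propan-2-yl)carbamate, via N-silyl carbamate 9 (not isolated), via aryllithium 10 (not isolated), via C-silylated N-silyl carbamate 11 (not isolated)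
Conditions: TMSOTf, TMEDA, Et2O, 0 → 23 °C; n-BuLi, TMEDA, −78 °C; TMSCl, −78 → 23 °C; aq. NH4Cl
Reagents that add atoms: chlorotrimethylsilane, C[Si](C)(C)Cl
Why: Directed ortho-metalation: after N-silylation of the secondary carbamate, butyllithium removes the ring proton between the carbamate and a MOM-oxy group (the only two ring hydrogens are equivalent by symmetry) and the aryllithium is silylated by TMSCl; the N-silyl group is lost on aqueous work-up.

Step 6
Reactants: 12 3,5-bis(methoxymethoxy)-4-(2-methylbut-3-en-2-yl)-2-(trimethylsilyl)phenyl N-(propan-2-yl)carbamate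
Product: 14 3,5-bis(methoxymethoxy)-4-(2-methylbut-3-en-2-yl)-2-(trimethylsilyl)phenyl trifluoromethanesulfonate, via silylphenol 13 (not isolated)
Conditions: DBU, Et2NH, MeCN, 40 °C; then PhNTf2, 23 °C
Reagents that add atoms: N-phenylbis(trifluoromethanesulfonimide), O=S(=O)(N(c1ccccc1)S(=O)(=O)C(F)(F)F)C(F)(F)F
Why: Base-induced E1cB loss of isopropyl isocyanate from the N–H carbamate (the isocyanate is trapped by diethylamine) gives the ortho-silylphenoxide, which is triflated in the same flask by PhNTf2 (phenol triflation).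

Step 7
Reactants: 15 methyl (E)-3-(4-hydroxyphenyl)prop-2-enoate
Product: 16 methyl (E)-3-[4-(methoxymethoxy)phenyl]prop-2-enoate
Conditions: MOMCl, iPr2NEt, CH2Cl2, 0 → 23 °C
Reagents that add atoms: chloromethyl methyl ether, COCCl
Why: MOM protection of the phenol by O-alkylation; the acetal survives the buffered oxidation, the fluoride step and is removed by acid at the end.

Step 8
Reactants: 16 methyl (E)-3-[4-(methoxymethoxy)phenyl]prop-2-enoate
Product: 17 methyl (2R,3S)-3-[4-(methoxymethoxy)phenyl]oxirane-2-carboxylate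
Conditions: 4,5-di-O-acetyl-1,2-O-isopropylidene-β-L-erythro-2,3-hexodiulo-2,6-pyranose (0.3 equiv), KHSO5 (as 2KHSO5·KHSO4·K2SO4), NaHCO3, Bu4NHSO4, MeCN–aq. Na2EDTA, 0 °C
Reagents that add atoms: potassium peroxymonosulfate, [K+].[O-]S(=O)(=O)OO
Why: Shi-type asymmetric epoxidation by a chiral dioxirane made in the flask from the ketone and KHSO5: oxygen transfer is concerted, so the E-alkene gives the trans-epoxide, and the L-series ketone, mirror image of the D-fructose-derived catalyst that is expected to give (2S,3R)-glycidates from E-cinnamates, should deliver the (2R,3S)-epoxide through the spiro transition state.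

Step 9
Reactants: 17 methyl (2R,3S)-3-[4-(methoxymethoxy)phenyl]oxirane-2-carboxylate
Product: 18 potassium (2R,3S)-3-[4-(methoxymethoxy)phenyl]oxirane-2-carboxylate
Conditions: KOSiMe3 (1.0 equiv), THF, 0 → 23 °C; salt filtered and dried under argon
Reagents that add atoms: potassium trimethylsilanolate, C[Si](C)(C)[O-].[K+]
Why: Ester cleavage by potassium trimethylsilanolate in an aprotic solvent gives the anhydrous potassium carboxylate directly and never passes through the free glycidic acid; neither epoxide carbon is touched.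

Step 10
Reactants: 14 3,5-bis(methoxymethoxy)-4-(2-methylbut-3-en-2-yl)-2-(trimethylsilyl)phenyl trifluoromethanesulfonate; 18 potassium (2R,3S)-3-[4-(methoxymethoxy)phenyl]oxirane-2-carboxylate
Product: 22 [6-hydroxy-2,4-bis(methoxymethoxy)-3-(2-methylbut-3-en-2-yl)phenyl][(2R,3S)-3-[4-(methoxymethoxy)phenyl]oxiran-2-yl]methanone, via aryne 19 (not isolated), via ortho-potassioaryl ester 20 (not isolated), via potassium phenoxide 21 (not isolated)
Conditions: KF (3 equiv), 18-crown-6 (3 equiv), THF, 0 → 23 °C, 14 added slowly to 18 (1.5 equiv); then aq. NH4Cl, 0 °C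
Reagents that add atoms: none
Why: Proposed new method: fluoride removes the silyl group of 14 and triflate leaves to give aryne 19, the carboxylate oxygen of 18 adds to the aryne carbon remote from the flanking MOM-oxy group (the future C8a) because that substituent distorts the aryne and stabilises by induction the negative charge building on the neighbouring carbon (the future C4a), and aryl anion 20 results. With no proton donor in the flask (preformed potassium salt, aprotic solvent) the anion should attack its own ester carbonyl through a four-membered transition structure, so that the acyl group moves from oxygen to carbon (anionic Fries-type 1,3-shift) and the chelated phenoxide 21 is formed, which is protonated on work-up. The closest known reaction type is the fluoride-induced insertion of arynes into the C–O bond of carboxylic acids to give ortho-hydroxyaryl ketones, which has not been run on an epoxy carboxylate. No ring is closed and no stereocentre is made in this step: bonds O1–C8a and C4–C4a are formed and both epoxide carbons are carried through unchanged, since the carbonyl is never enolised. The selectivities needed are the site of carboxylate addition, secured by the alkoxy group next to the aryne, acyl shift ahead of protonation, secured by the absence of acid, and survival of the epoxide beside the phenoxide, for which the low temperature, the excess of 18 and the slow addition of 14 are chosen.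

Step 11
Reactants: 22 [6-hydroxy-2,4-bis(methoxymethoxy)-3-(2-methylbut-3-en-2-yl)phenyl][(2R,3S)-3-[4-(methoxymethoxy)phenyl]oxiran-2-yl]methanone
Product: 23 (2R,3R)-3-hydroxy-5,7-bis(methoxymethoxy)-2-[4-(methoxymethoxy)phenyl]-6-(2-methylbut-3-en-2-yl)-2,3-dihydro-4H-chromen-4-one
Conditions: (+)-camphor-10-sulfonic acid (0.1 equiv), CH2Cl2, −20 → 0 °C
Reagents that add atoms: none
Why: Acid-promoted intramolecular epoxide opening (6-endo closure of ring C): the protonated epoxide lengthens its bond to the carbon bearing the 4-alkoxyphenyl group and the C8a phenol attacks that carbon anti to the leaving oxygen, so C2 is set (R) by inversion while C3 keeps the (R) configuration of the glycidate α-carbon; attack at the carbon next to the ketone (5-exo) is disfavoured because that carbon cannot carry positive charge.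

Step 12
Reactants: 23 (2R,3R)-3-hydroxy-5,7-bis(methoxymethoxy)-2-[4-(methoxymethoxy)phenyl]-6-(2-methylbut-3-en-2-yl)-2,3-dihydro-4H-chromen-4-one
Product: 24 (2R,3R)-3,5,7-trihydroxy-2-(4-hydroxyphenyl)-6-(2-methylbut-3-en-2-yl)-2,3-dihydro-4H-chromen-4-one (CNP0527000.1)
Conditions: HCl (3 M in MeOH), MeOH–THF, 40 °C, argon
Reagents that add atoms: none
Why: Acid-catalysed acetal exchange with methanol (MOM removal) frees the three phenols; the mild temperature should spare the monosubstituted alkene and avoid enolisation at C3.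

**Compound list**

1 | phloroglucinol (benzene-1,3,5-triol) | Oc1cc(O)cc(O)c1 | starting material
2 | 3-methylbut-2-en-1-ol (prenol) | CC(C)=CCO | starting material
3 | 5-[(3-methylbut-2-en-1-yl)oxy]benzene-1,3-diol | CC(C)=CCOc1cc(O)cc(O)c1 | intermediate
4 | 1-[(3-methylbut-2-en-1-yl)oxy]-3,5-bis(trimethylsilyloxy)benzene (formed in the flask) | CC(C)=CCOc1cc(O[Si](C)(C)C)cc(O[Si](C)(C)C)c1 | intermediate
5 | 2-(2-methylbut-3-en-2-yl)-1,3,5-tris(trimethylsilyloxy)benzene (formed in the flask) | C=CC(C)(C)c1c(O[Si](C)(C)C)cc(O[Si](C)(C)C)cc1O[Si](C)(C)C | intermediate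
6 | 2-(2-methylbut-3-en-2-yl)benzene-1,3,5-triol | C=CC(C)(C)c1c(O)cc(O)cc1O | intermediate
7 | 3,5-dihydroxy-4-(2-methylbut-3-en-2-yl)phenyl N-(propan-2-yl)carbamate | C=CC(C)(C)c1c(O)cc(OC(=O)NC(C)C)cc1O | intermediate
8 | 3,5-bis(methoxymethoxy)-4-(2-methylbut-3-en-2-yl)phenyl N-(propan-2-yl)carbamate | C=CC(C)(C)c1c(OCOC)cc(OC(=O)NC(C)C)cc1OCOC | intermediate
9 | 3,5-bis(methoxymethoxy)-4-(2-methylbut-3-en-2-yl)phenyl N-(propan-2-yl)-N-(trimethylsilyl)carbamate (formed in the flask) | C=CC(C)(C)c1c(OCOC)cc(OC(=O)N(C(C)C)[Si](C)(C)C)cc1OCOC | intermediate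
10 | 2-lithio-3,5-bis(methoxymethoxy)-4-(2-methylbut-3-en-2-yl)phenyl N-(propan-2-yl)-N-(trimethylsilyl)carbamate (formed in the flask) | C=CC(C)(C)c1c(OCOC)cc(OC(=O)N(C(C)C)[Si](C)(C)C)c([Li])c1OCOC | intermediate
11 | 3,5-bis(methoxymethoxy)-4-(2-methylbut-3-en-2-yl)-2-(trimethylsilyl)phenyl N-(propan-2-yl)-N-(trimethylsilyl)carbamate (formed in the flask) | C=CC(C)(C)c1c(OCOC)cc(OC(=O)N(C(C)C)[Si](C)(C)C)c([Si](C)(C)C)c1OCOC | intermediate
12 | 3,5-bis(methoxymethoxy)-4-(2-methylbut-3-en-2-yl)-2-(trimethylsilyl)phenyl N-(propan-2-yl)carbamate | C=CC(C)(C)c1c(OCOC)cc(OC(=O)NC(C)C)c([Si](C)(C)C)c1OCOC | intermediate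
13 | 3,5-bis(methoxymethoxy)-4-(2-methylbut-3-en-2-yl)-2-(trimethylsilyl)phenol (formed in the flask as its amidinium phenoxide) | C=CC(C)(C)c1c(OCOC)cc(O)c([Si](C)(C)C)c1OCOC | intermediate
14 | 3,5-bis(methoxymethoxy)-4-(2-methylbut-3-en-2-yl)-2-(trimethylsilyl)phenyl trifluoromethanesulfonate | C=CC(C)(C)c1c(OCOC)cc(OS(=O)(=O)C(F)(F)F)c([Si](C)(C)C)c1OCOC | intermediate
15 | methyl (E)-3-(4-hydroxyphenyl)prop-2-enoate (methyl 4-hydroxycinnamate) | COC(=O)/C=C/c1ccc(O)cc1 | starting material
16 | methyl (E)-3-[4-(methoxymethoxy)phenyl]prop-2-enoate | COC(=O)/C=C/c1ccc(OCOC)cc1 | intermediate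
17 | methyl (2R,3S)-3-[4-(methoxymethoxy)phenyl]oxirane-2-carboxylate (trans) | COC(=O)[C@@H]1O[C@H]1c1ccc(OCOC)cc1 | intermediate
18 | potassium (2R,3S)-3-[4-(methoxymethoxy)phenyl]oxirane-2-carboxylate | [K+].[O-]C(=O)[C@@H]1O[C@H]1c1ccc(OCOC)cc1 | intermediate
19 | 3,5-bis(methoxymethoxy)-4-(2-methylbut-3-en-2-yl)-1,2-didehydrobenzene (aryne, formed in the flask) | C=CC(C)(C)C1=C(OCOC)C#CC=C1OCOC | intermediate
20 | 3,5-bis(methoxymethoxy)-4-(2-methylbut-3-en-2-yl)-2-potassiophenyl (2R,3S)-3-[4-(methoxymethoxy)phenyl]oxirane-2-carboxylate (formed in the flask) | C=CC(C)(C)c1c(OCOC)cc(OC(=O)[C@@H]2O[C@H]2c2ccc(OCOC)cc2)c([K])c1OCOC | intermediate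
21 | potassium 3,5-bis(methoxymethoxy)-4-(2-methylbut-3-en-2-yl)-2-{(2R,3S)-3-[4-(methoxymethoxy)phenyl]oxirane-2-carbonyl}phenoxide (formed in the flask) | [K+].C=CC(C)(C)c1c(OCOC)cc([O-])c(c1OCOC)C(=O)[C@@H]1O[C@H]1c1ccc(OCOC)cc1 | intermediate
22 | [6-hydroxy-2,4-bis(methoxymethoxy)-3-(2-methylbut-3-en-2-yl)phenyl][(2R,3S)-3-[4-(methoxymethoxy)phenyl]oxiran-2-yl]methanone | C=CC(C)(C)c1c(OCOC)cc(O)c(c1OCOC)C(=O)[C@@H]1O[C@H]1c1ccc(OCOC)cc1 | intermediate
23 | (2R,3R)-3-hydroxy-5,7-bis(methoxymethoxy)-2-[4-(methoxymethoxy)phenyl]-6-(2-methylbut-3-en-2-yl)-2,3-dihydro-4H-chromen-4-one (2,3-trans) | C=CC(C)(C)c1c(OCOC)cc2c(c1OCOC)C(=O)[C@H](O)[C@@H](c1ccc(OCOC)cc1)O2 | intermediate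
24 | (2R,3R)-3,5,7-trihydroxy-2-(4-hydroxyphenyl)-6-(2-methylbut-3-en-2-yl)-2,3-dihydro-4H-chromen-4-one (CNP0527000.1) | C=CC(C)(C)c1c(O)cc2c(c1O)C(=O)[C@H](O)[C@@H](c1ccc(O)cc1)O2 | target

**Step count and risks**

Total steps: 12. Longest linear sequence: 9 steps (steps 1–6, then 10, 11, 12).

Steps most likely to fail:

1. Step 10 (key step). What may go wrong: protonation of aryl anion 20 before the acyl shift (plain O-arylation), O-arylation of the product phenoxide by a second aryne, or opening of the epoxide by the phenoxide or by fluoride in the basic medium. Fallback: the C4–C4a bond would be made by directed ortho-metalation instead of aryne chemistry, setting out from carbamate 8 and ester 17. Ester 17 would be treated with MeNH(OMe)·HCl and iPrMgCl (THF, −20 °C) to give the Weinreb amide F1. Carbamate 8 would be N-silylated and lithiated exactly as in step 5 (through 9 to aryllithium 10), and 10 would be quenched at −78 °C with F1 in place of TMSCl to give the N-silyl ortho-acyl carbamate F2, which loses its N-silyl group on aqueous work-up to give the ortho-acyl carbamate F3. Brief treatment of F3 with Et2NH and DBU (MeCN, 0 °C) would expel isopropyl isocyanate and bring the route back to epoxy ketone 22.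

2. Step 11. What may go wrong: attack of the phenol at the carbon next to the ketone (five-membered ring), 1,2-shift of the aroyl group in the benzylic cation, or loss of configuration at C2 through a long-lived cation.

3. Step 3. What may go wrong: carbamoylation at one of the hindered hydroxyls or twofold carbamoylation. Fallback: setting out from triol 6, the unhindered hydroxyl would be marked by a reagent that discriminates by size, TIPSCl with imidazole (DMF, 0 °C), to give the mono-silyl ether F4. The two hindered phenols would then be protected with MOMCl and iPr2NEt to give the bis-MOM silyl ether F5, and Bu4NF (THF, 0 °C) would free the single phenol F6. Carbamoylation of F6 with iPrNCO and Et3N needs no selectivity and returns the route to 8.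

**Further compounds**

F1 | step 10 | (2R,3S)-N-methoxy-N-methyl-3-[4-(methoxymethoxy)phenyl]oxirane-2-carboxamide | CON(C)C(=O)[C@@H]1O[C@H]1c1ccc(OCOC)cc1
F2 | step 10 | 3,5-bis(methoxymethoxy)-4-(2-methylbut-3-en-2-yl)-2-{(2R,3S)-3-[4-(methoxymethoxy)phenyl]oxirane-2-carbonyl}phenyl N-(propan-2-yl)-N-(trimethylsilyl)carbamate | C=CC(C)(C)c1c(OCOC)cc(OC(=O)N(C(C)C)[Si](C)(C)C)c(c1OCOC)C(=O)[C@@H]1O[C@H]1c1ccc(OCOC)cc1
F3 | step 10 | 3,5-bis(methoxymethoxy)-4-(2-methylbut-3-en-2-yl)-2-{(2R,3S)-3-[4-(methoxymethoxy)phenyl]oxirane-2-carbonyl}phenyl N-(propan-2-yl)carbamate | C=CC(C)(C)c1c(OCOC)cc(OC(=O)NC(C)C)c(c1OCOC)C(=O)[C@@H]1O[C@H]1c1ccc(OCOC)cc1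
F4 | step 3 | 2-(2-methylbut-3-en-2-yl)-5-{[tri(propan-2-yl)silyl]oxy}benzene-1,3-diol | C=CC(C)(C)c1c(O)cc(O[Si](C(C)C)(C(C)C)C(C)C)cc1O
F5 | step 3 | [3,5-bis(methoxymethoxy)-4-(2-methylbut-3-en-2-yl)phenoxy]tri(propan-2-yl)silane | C=CC(C)(C)c1c(OCOC)cc(O[Si](C(C)C)(C(C)C)C(C)C)cc1OCOC
F6 | step 3 | 3,5-bis(methoxymethoxy)-4-(2-methylbut-3-en-2-yl)phenol | C=CC(C)(C)c1c(OCOC)cc(O)cc1OCOC
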